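## Retrosynthetic overview

1. Target ⇐ its 4‑O‑PMB ether ⇐ C7–OH‑directed Sharpless epoxidation of the E‑5,6‑olefin of a 10‑membered lactone (oxirane = second ring).
2. 10‑Membered lactone (first ring) ⇐ ring‑closing metathesis at C5=C6 of a diene ester.
3. C3–C4 bond ⇐ β‑formyl ester + (Z)‑1‑(PMB‑oxy)allyl boron nucleophile, a carbonyl‑level, oxygen‑bearing carbon used as a carbanion (3,4‑syn).
4. C7–C8 bond ⇐ α‑acyloxy aldehyde (ozonolysis of an oct‑1‑en‑3‑yl ester, C9 from the pool) + (E)‑1‑(silyloxy)allyl boron nucleophile (7,8‑anti, 8,9‑anti); the freed C8–OH takes the side‑chain acid.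
5. Side‑chain acid ⇐ tiglic acid (asymmetric hydrogenation) and a Wittig olefination.

Assumption: atom numbers in the text follow the lactone (C1 = lactone carbonyl, C9 = pentyl‑bearing carbinol carbon), and every compound marked "starting material" in the list is bought as a catalogue item.

## Route

Step 1
Reactants: 1 tiglic acid [(2E)‑2‑methylbut‑2‑enoic acid]
Product: 2 (2R)‑2‑methylbutanoic acid
Conditions: H2 (4 atm), Ru(OAc)2[(R)‑H8‑BINAP] (0.5 mol %), MeOH, 20 °C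
Reagents that add atoms: none
Why: Noyori asymmetric hydrogenation of an α,β‑unsaturated acid, in which the carboxylate‑bound chiral ruthenium diphosphine adds H2 to one olefin face and sets the side‑chain stereocentre (R, about 95% ee, the ligand antipode being the one that gives the R acid).

Step 2
Reactants: 2 (2R)‑2‑methylbutanoic acid
Product: 3 (2R)‑2‑methylbutan‑1‑ol
Conditions: BH3·THF, THF, 0 → 20 °C; aq. work‑up
Reagents that add atoms: none
Why: Chemoselective borane reduction of a carboxylic acid to the primary alcohol, under which the α‑stereocentre cannot enolise and is retained.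

Step 3
Reactants: 3 (2R)‑2‑methylbutan‑1‑ol; 4 ethyl 2‑(triphenyl‑λ5‑phosphanylidene)propanoate
Product: 6 ethyl (2E,4R)‑2,4‑dimethylhex‑2‑enoate, via (2R)‑2‑methylbutanal 5 (not isolated)
Conditions: TEMPO (10 mol %), PhI(OAc)2, CH2Cl2, 20 °C; then 4, 40 °C
Reagents that add atoms: none
Why: One‑pot oxoammonium (TEMPO/PhI(OAc)2) oxidation and Wittig olefination, in which the volatile, epimerisable aldehyde is trapped as it forms by the stabilised ylide to give the E trisubstituted enoate (typically >95:5) without touching C4.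

Step 4
Reactants: 6 ethyl (2E,4R)‑2,4‑dimethylhex‑2‑enoate
Product: 7 (2E,4R)‑2,4‑dimethylhex‑2‑enoic acid
Conditions: LiOH, THF/MeOH/H2O, 40 °C; then 1 M HCl
Reagents that add atoms: lithium hydroxide, [Li+].[OH-]
Why: Saponification by acyl–oxygen cleavage, which leaves the olefin geometry and the γ‑stereocentre unchanged because hydroxide does not deprotonate the γ‑position.

Step 5
Reactants: 8 1‑methoxy‑4‑[(prop‑2‑yn‑1‑yloxy)methyl]benzene
Product: 9 1‑methoxy‑4‑[(propa‑1,2‑dien‑1‑yloxy)methyl]benzene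
Conditions: KOtBu (0.2 equiv), THF, 20 °C
Reagents that add atoms: none
Why: Base‑catalysed prototropic propargyl‑to‑allenyl ether isomerisation, driven to the conjugated alkoxyallene, with no stereocentre involved.

Step 6
Reactants: 10 (3R)‑oct‑1‑en‑3‑ol; 11 3,3‑dimethoxypropanoic acid
Product: 12 (3R)‑oct‑1‑en‑3‑yl 3,3‑dimethoxypropanoate
Conditions: DCC, DMAP (cat.), CH2Cl2, 0 → 20 °C
Reagents that add atoms: none
Why: Steglich esterification that forms the future lactone C–O bond at the outset with retention at C9 (the carbinol C–O bond is not broken) and carries C1–C3 with C3 masked as a dimethyl acetal.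

Step 7
Reactants: 12 (3R)‑oct‑1‑en‑3‑yl 3,3‑dimethoxypropanoate
Product: 14 (2R)‑1‑oxoheptan‑2‑yl 3,3‑dimethoxypropanoate, via ozonide 13 (not isolated)
Conditions: O3, CH2Cl2, −78 °C; then PPh3, −78 → 20 °C
Reagents that add atoms: ozone, [O-][O+]=O
Why: Ozonolysis with reductive work‑up cleaves the only olefin to the C8 aldehyde while ester and acetal are inert at −78 °C, and the configurationally labile α‑acyloxy aldehyde is used crude so that C9 is not epimerised.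

Step 8
Reactants: 14 (2R)‑1‑oxoheptan‑2‑yl 3,3‑dimethoxypropanoate; 15 tert‑butyldimethyl{[(2E)‑3‑(4,4,5,5‑tetramethyl‑1,3,2‑dioxaborolan‑2‑yl)prop‑2‑en‑1‑yl]oxy}silane
Product: 17 (3S,4R,5R)‑3‑[(tert‑butyldimethylsilyl)oxy]‑4‑hydroxydec‑1‑en‑5‑yl 3,3‑dimethoxypropanoate, via allylboronate 16 (not isolated)
Conditions: 15, [Ir(cod)(PPh2Me)2]PF6 (3 mol %, H2‑activated), THF, 20 °C; then 14, 0 → 20 °C, 24 h; pH 7 buffer work‑up
Reagents that add atoms: none
Why: γ‑(Silyloxy)allylboration after iridium‑catalysed olefin transposition, in which the oxygen‑bearing carbon of 16 (a 1‑silyloxyallyl carbanion equivalent, a carbonyl‑level carbon used as nucleophile) bonds to the aldehyde carbon through a closed chair transition state, the E geometry of the boronate giving the 7,8‑anti relationship and Cornforth/Felkin–Anh attack anti to the α‑acyloxy group giving the 8,9‑anti relationship, so that C7 and C8 are set from C9 and C8–OH is left free beside a silylated C7–O.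

Step 9
Reactants: 17 (3S,4R,5R)‑3‑[(tert‑butyldimethylsilyl)oxy]‑4‑hydroxydec‑1‑en‑5‑yl 3,3‑dimethoxypropanoate; 7 (2E,4R)‑2,4‑dimethylhex‑2‑enoic acid
Product: 18 (3S,4R,5R)‑3‑[(tert‑butyldimethylsilyl)oxy]‑5‑[(3,3‑dimethoxypropanoyl)oxy]dec‑1‑en‑4‑yl (2E,4R)‑2,4‑dimethylhex‑2‑enoate
Conditions: 2‑methyl‑6‑nitrobenzoic anhydride (MNBA), DMAP, Et3N, CH2Cl2, 20 °C
Reagents that add atoms: none
Why: Shiina esterification acylates the only free hydroxyl (C8–OH) with retention and fast enough to outrun 1,2‑migration of the neighbouring C9 ester, so the side chain is placed on C8 and nowhere else.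

Step 10
Reactants: 18 (3S,4R,5R)‑3‑[(tert‑butyldimethylsilyl)oxy]‑5‑[(3,3‑dimethoxypropanoyl)oxy]dec‑1‑en‑4‑yl (2E,4R)‑2,4‑dimethylhex‑2‑enoate
Product: 19 (3S,4R,5R)‑3‑[(tert‑butyldimethylsilyl)oxy]‑5‑[(3‑oxopropanoyl)oxy]dec‑1‑en‑4‑yl (2E,4R)‑2,4‑dimethylhex‑2‑enoate
Conditions: LiBF4, MeCN/H2O (50:1), 20 °C
Reagents that add atoms: water, O
Why: Mild, nearly neutral acetal hydrolysis unmasks the C3 aldehyde while the silyl ether, both esters and the olefin survive, and the β‑formyl ester is used at once.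

Step 11
Reactants: 19 (3S,4R,5R)‑3‑[(tert‑butyldimethylsilyl)oxy]‑5‑[(3‑oxopropanoyl)oxy]dec‑1‑en‑4‑yl (2E,4R)‑2,4‑dimethylhex‑2‑enoate; 9 1‑methoxy‑4‑[(propa‑1,2‑dien‑1‑yloxy)methyl]benzene
Product: 21 (3S,4R,5R)‑3‑[(tert‑butyldimethylsilyl)oxy]‑4‑{[(2E,4R)‑2,4‑dimethylhex‑2‑enoyl]oxy}dec‑1‑en‑5‑yl (3R,4R)‑3‑hydroxy‑4‑[(4‑methoxyphenyl)methoxy]hex‑5‑enoate, via allylborane 20 (not isolated)
Conditions: (−)‑Ipc2BH [from (+)‑α‑pinene], 9 (slight excess over B–H), THF, −25 → 0 °C; then 19, −78 °C; then HOCH2CH2NH2, 20 °C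
Reagents that add atoms: none
Why: Brown alkoxyallylboration with the reagent made by hydroboration of the alkoxyallene (boron to the terminal carbon, anti to the alkoxy group, giving the Z γ‑alkoxyallylborane), whose oxygen‑bearing carbon, again a carbonyl‑level carbon acting as nucleophile, attacks the Si face of the aldehyde through a chair transition state under control of the isopinocampheyl groups, giving the 3,4‑syn diol monoether with 3R (lactone numbering) while esters and olefins are untouched at −78 °C.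

Step 12
Reactants: 21 (3S,4R,5R)‑3‑[(tert‑butyldimethylsilyl)oxy]‑4‑{[(2E,4R)‑2,4‑dimethylhex‑2‑enoyl]oxy}dec‑1‑en‑5‑yl (3R,4R)‑3‑hydroxy‑4‑[(4‑methoxyphenyl)methoxy]hex‑5‑enoate
Product: 22 (4R,5R,6E,8S,9R,10R)‑8‑[(tert‑butyldimethylsilyl)oxy]‑4‑hydroxy‑5‑[(4‑methoxyphenyl)methoxy]‑2‑oxo‑10‑pentyl‑3,4,5,8,9,10‑hexahydro‑2H‑oxecin‑9‑yl (2E,4R)‑2,4‑dimethylhex‑2‑enoate
Conditions: second‑generation Grubbs catalyst RuCl2(=CHPh)(H2IMes)(PCy3) (10 mol %), CH2Cl2 (1 mM), 40 °C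
Reagents that add atoms: none
Why: Ring‑closing olefin metathesis at high dilution closes the 10‑membered lactone (first ring) with loss of ethene, the two termini being flanked by acyclic oxygenated carbons, the pattern that in 4,7‑dioxygenated nonenolide precursors leads to the E ring olefin, and no stereocentre is touched.

Step 13
Reactants: 22 (the silyl ether lactone of step 12)
Product: 23 (4R,5R,6E,8S,9S,10R)‑4,8‑dihydroxy‑5‑[(4‑methoxyphenyl)methoxy]‑2‑oxo‑10‑pentyl‑3,4,5,8,9,10‑hexahydro‑2H‑oxecin‑9‑yl (2E,4R)‑2,4‑dimethylhex‑2‑enoate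
Conditions: HF·pyridine, pyridine, THF, 0 → 20 °C
Reagents that add atoms: none
Why: Buffered fluoride desilylation frees the C7 allylic alcohol under mildly acidic conditions that do not provoke acyl migration or lactone opening and leave the PMB ether in place.

Step 14
Reactants: 23 (the C7 allylic alcohol of step 13)
Product: 24 (1R,2S,3S,4R,8R,9S,10S)‑2,8‑dihydroxy‑9‑[(4‑methoxyphenyl)methoxy]‑6‑oxo‑4‑pentyl‑5,11‑dioxabicyclo[8.1.0]undecan‑3‑yl (2E,4R)‑2,4‑dimethylhex‑2‑enoate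
Conditions: Ti(OiPr)4 (0.5 equiv), D‑(−)‑diisopropyl tartrate (0.6 equiv), t‑BuOOH (2 equiv), 4 Å MS, CH2Cl2, −20 °C
Reagents that add atoms: tert‑butyl hydroperoxide, CC(C)(C)OO
Why: Sharpless asymmetric epoxidation of a secondary E‑allylic alcohol in its matched pairing, D‑(−)‑tartrate delivering oxygen from the C7 hydroxyl to the olefin face that gives the erythro epoxy alcohol, so that reagent and substrate control converge on the trans (5S,6R) oxirane (second ring) while the C4 oxygen is masked as its PMB ether and cannot direct to the other face.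

Step 15
Reactants: 24 (the PMB‑protected epoxide of step 14)
Product: 25 (1R,2S,3S,4R,8R,9S,10R)‑2,8,9‑trihydroxy‑6‑oxo‑4‑pentyl‑5,11‑dioxabicyclo[8.1.0]undecan‑3‑yl (2E,4R)‑2,4‑dimethylhex‑2‑enoate
Conditions: DDQ, CH2Cl2/pH 7 phosphate buffer (10:1), 0 °C
Reagents that add atoms: none
Why: Oxidative cleavage of the PMB ether by DDQ in buffered wet solvent is neutral, so the epoxide, the C8 ester (no migration to C7–OH) and the lactone (no translactonisation to the γ‑lactone) survive and the target is released.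

## Compound list

1 | tiglic acid, (2E)‑2‑methylbut‑2‑enoic acid | C/C=C(\C)C(=O)O | starting material
2 | (2R)‑2‑methylbutanoic acid | CC[C@@H](C)C(=O)O | intermediate
3 | (2R)‑2‑methylbutan‑1‑ol | CC[C@@H](C)CO | intermediate
4 | ethyl 2‑(triphenyl‑λ5‑phosphanylidene)propanoate | CCOC(=O)C(C)=P(c1ccccc1)(c1ccccc1)c1ccccc1 | starting material
5 | (2R)‑2‑methylbutanal | CC[C@@H](C)C=O | intermediate
6 | ethyl (2E,4R)‑2,4‑dimethylhex‑2‑enoate | CCOC(=O)/C(C)=C/[C@H](C)CC | intermediate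
7 | (2E,4R)‑2,4‑dimethylhex‑2‑enoic acid | OC(=O)/C(C)=C/[C@H](C)CC | intermediate
8 | 1‑methoxy‑4‑[(prop‑2‑yn‑1‑yloxy)methyl]benzene | COc1ccc(COCC#C)cc1 | starting material
9 | 1‑methoxy‑4‑[(propa‑1,2‑dien‑1‑yloxy)methyl]benzene | COc1ccc(COC=C=C)cc1 | intermediate
10 | (3R)‑oct‑1‑en‑3‑ol | CCCCC[C@@H](O)C=C | starting material
11 | 3,3‑dimethoxypropanoic acid | COC(OC)CC(=O)O | starting material
12 | (3R)‑oct‑1‑en‑3‑yl 3,3‑dimethoxypropanoate | CCCCC[C@@H](OC(=O)CC(OC)OC)C=C | intermediate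
13 | (1R)‑1‑(1,2,4‑trioxolan‑3‑yl)hexyl 3,3‑dimethoxypropanoate (ozonide, both epimers at the trioxolane carbon) | CCCCC[C@@H](OC(=O)CC(OC)OC)C1OCOO1 | intermediate
14 | (2R)‑1‑oxoheptan‑2‑yl 3,3‑dimethoxypropanoate | CCCCC[C@@H](OC(=O)CC(OC)OC)C=O | intermediate
15 | tert‑butyldimethyl{[(2E)‑3‑(4,4,5,5‑tetramethyl‑1,3,2‑dioxaborolan‑2‑yl)prop‑2‑en‑1‑yl]oxy}silane | CC(C)(C)[Si](C)(C)OC/C=C/B1OC(C)(C)C(C)(C)O1 | starting material
16 | tert‑butyldimethyl{[(1E)‑3‑(4,4,5,5‑tetramethyl‑1,3,2‑dioxaborolan‑2‑yl)prop‑1‑en‑1‑yl]oxy}silane | CC(C)(C)[Si](C)(C)O/C=C/CB1OC(C)(C)C(C)(C)O1 | intermediate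
17 | (3S,4R,5R)‑3‑[(tert‑butyldimethylsilyl)oxy]‑4‑hydroxydec‑1‑en‑5‑yl 3,3‑dimethoxypropanoate | CCCCC[C@@H](OC(=O)CC(OC)OC)[C@@H](O)[C@@H](O[Si](C)(C)C(C)(C)C)C=C | intermediate
18 | (3S,4R,5R)‑3‑[(tert‑butyldimethylsilyl)oxy]‑5‑[(3,3‑dimethoxypropanoyl)oxy]dec‑1‑en‑4‑yl (2E,4R)‑2,4‑dimethylhex‑2‑enoate | CCCCC[C@@H](OC(=O)CC(OC)OC)[C@@H](OC(=O)/C(C)=C/[C@H](C)CC)[C@@H](O[Si](C)(C)C(C)(C)C)C=C | intermediate
19 | (3S,4R,5R)‑3‑[(tert‑butyldimethylsilyl)oxy]‑5‑[(3‑oxopropanoyl)oxy]dec‑1‑en‑4‑yl (2E,4R)‑2,4‑dimethylhex‑2‑enoate | CCCCC[C@@H](OC(=O)CC=O)[C@@H](OC(=O)/C(C)=C/[C@H](C)CC)[C@@H](O[Si](C)(C)C(C)(C)C)C=C | intermediate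
20 | [(2Z)‑3‑[(4‑methoxyphenyl)methoxy]prop‑2‑en‑1‑yl]bis[(−)‑isopinocampheyl]borane (isopinocampheyl groups from (+)‑α‑pinene) | COc1ccc(CO/C=C\CB([C@@H]2C[C@@H]3C[C@H]([C@H]2C)C3(C)C)[C@@H]2C[C@@H]3C[C@H]([C@H]2C)C3(C)C)cc1 | intermediate
21 | (3S,4R,5R)‑3‑[(tert‑butyldimethylsilyl)oxy]‑4‑{[(2E,4R)‑2,4‑dimethylhex‑2‑enoyl]oxy}dec‑1‑en‑5‑yl (3R,4R)‑3‑hydroxy‑4‑[(4‑methoxyphenyl)methoxy]hex‑5‑enoate | CCCCC[C@@H](OC(=O)C[C@@H](O)[C@H](OCc1ccc(OC)cc1)C=C)[C@@H](OC(=O)/C(C)=C/[C@H](C)CC)[C@@H](O[Si](C)(C)C(C)(C)C)C=C | intermediate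
22 | (4R,5R,6E,8S,9R,10R)‑8‑[(tert‑butyldimethylsilyl)oxy]‑4‑hydroxy‑5‑[(4‑methoxyphenyl)methoxy]‑2‑oxo‑10‑pentyl‑3,4,5,8,9,10‑hexahydro‑2H‑oxecin‑9‑yl (2E,4R)‑2,4‑dimethylhex‑2‑enoate | CCCCC[C@H]1OC(=O)C[C@@H](O)[C@H](OCc2ccc(OC)cc2)/C=C/[C@H](O[Si](C)(C)C(C)(C)C)[C@@H]1OC(=O)/C(C)=C/[C@H](C)CC | intermediate
23 | (4R,5R,6E,8S,9S,10R)‑4,8‑dihydroxy‑5‑[(4‑methoxyphenyl)methoxy]‑2‑oxo‑10‑pentyl‑3,4,5,8,9,10‑hexahydro‑2H‑oxecin‑9‑yl (2E,4R)‑2,4‑dimethylhex‑2‑enoate | CCCCC[C@H]1OC(=O)C[C@@H](O)[C@H](OCc2ccc(OC)cc2)/C=C/[C@H](O)[C@@H]1OC(=O)/C(C)=C/[C@H](C)CC | intermediate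
24 | (1R,2S,3S,4R,8R,9S,10S)‑2,8‑dihydroxy‑9‑[(4‑methoxyphenyl)methoxy]‑6‑oxo‑4‑pentyl‑5,11‑dioxabicyclo[8.1.0]undecan‑3‑yl (2E,4R)‑2,4‑dimethylhex‑2‑enoate | CCCCC[C@H]1OC(=O)C[C@@H](O)[C@H](OCc2ccc(OC)cc2)[C@H]3O[C@@H]3[C@H](O)[C@@H]1OC(=O)/C(C)=C/[C@H](C)CC | intermediate
25 | (1R,2S,3S,4R,8R,9S,10R)‑2,8,9‑trihydroxy‑6‑oxo‑4‑pentyl‑5,11‑dioxabicyclo[8.1.0]undecan‑3‑yl (2E,4R)‑2,4‑dimethylhex‑2‑enoate | CCCCC[C@H]1OC(=O)C[C@@H](O)[C@H](O)[C@H]2O[C@@H]2[C@H](O)[C@@H]1OC(=O)/C(C)=C/[C@H](C)CC | target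

## Step count and risks

Total steps: 15. Longest linear sequence: 11 steps (1 to 25 through steps 1–4 and 9–15); counted from 10 the main chain is 10 steps (steps 6–15).

The three steps most likely to fail:

Step 12 (ring‑closing metathesis). The risks are the E/Z ratio and oligomerisation in closing a 10‑membered ring next to a bulky allylic silyl ether. The fallback changes the order of events and the substrate class. Set out from 21 and cleave the silyl ether first (HF·pyridine) to give (3S,4S,5R)‑4‑{[(2E,4R)‑2,4‑dimethylhex‑2‑enoyl]oxy}‑3‑hydroxydec‑1‑en‑5‑yl (3R,4R)‑3‑hydroxy‑4‑[(4‑methoxyphenyl)methoxy]hex‑5‑enoate F2. Then close the ring on the free C7 allylic alcohol with the same ruthenium carbene. The unprotected carbinol speeds loading of ruthenium at the C6 terminus and removes the large silyloxy group beside the forming olefin. The product is 23, where the route is rejoined.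

Step 14 (epoxidation inside the macrocycle). The risks are a slow reaction or the wrong face if the ring cannot adopt the titanium‑bound geometry. The fallback changes both the directing group and the oxidant. Set out from 22 and remove the PMB group first (DDQ, wet CH2Cl2) to give (4R,5R,6E,8S,9R,10R)‑8‑[(tert‑butyldimethylsilyl)oxy]‑4,5‑dihydroxy‑2‑oxo‑10‑pentyl‑3,4,5,8,9,10‑hexahydro‑2H‑oxecin‑9‑yl (2E,4R)‑2,4‑dimethylhex‑2‑enoate F3. Epoxidise F3 with mCPBA (NaHCO3, CH2Cl2, 0 °C) under hydrogen‑bond (Henbest) direction by the C4 hydroxyl. A peracid directed by an allylic hydroxyl on an E olefin favours the threo epoxy alcohol, which here is the same olefin face as in the main route, and the silyl ether at C7 cannot direct. This gives (1S,2S,3R,4R,8R,9S,10R)‑2‑[(tert‑butyldimethylsilyl)oxy]‑8,9‑dihydroxy‑6‑oxo‑4‑pentyl‑5,11‑dioxabicyclo[8.1.0]undecan‑3‑yl (2E,4R)‑2,4‑dimethylhex‑2‑enoate F4. HF·pyridine then gives 25 directly.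

Step 8 (first oxyallylation). The risks are a slow thermal addition of a pinacol boronate to a labile α‑acyloxy aldehyde, with epimerisation at C9, acyl migration or a modest diastereomer ratio. The fallback changes the nucleophile to an allylindium made by transmetalation. Set out from 14 and use (Z)‑tributyl{3‑[(tert‑butyldimethylsilyl)oxy]prop‑2‑en‑1‑yl}stannane F1, prepared from allyl tert‑butyldimethylsilyl ether by sec‑BuLi metalation and Bu3SnCl quench. With InCl3 in ethyl acetate at −78 °C, F1 gives the (E)‑γ‑silyloxyallylindium dichloride. This adds to 14 within minutes at −78 °C through a closed transition state and gives the same anti adduct 17, where the route is rejoined.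

Further compounds

F1 | step 8 | (Z)‑tributyl{3‑[(tert‑butyldimethylsilyl)oxy]prop‑2‑en‑1‑yl}stannane | CCCC[Sn](CCCC)(CCCC)C/C=C\O[Si](C)(C)C(C)(C)C
F2 | step 12 | (3S,4S,5R)‑4‑{[(2E,4R)‑2,4‑dimethylhex‑2‑enoyl]oxy}‑3‑hydroxydec‑1‑en‑5‑yl (3R,4R)‑3‑hydroxy‑4‑[(4‑methoxyphenyl)methoxy]hex‑5‑enoate | CCCCC[C@@H](OC(=O)C[C@@H](O)[C@H](OCc1ccc(OC)cc1)C=C)[C@@H](OC(=O)/C(C)=C/[C@H](C)CC)[C@@H](O)C=C
F3 | step 14 | (4R,5R,6E,8S,9R,10R)‑8‑[(tert‑butyldimethylsilyl)oxy]‑4,5‑dihydroxy‑2‑oxo‑10‑pentyl‑3,4,5,8,9,10‑hexahydro‑2H‑oxecin‑9‑yl (2E,4R)‑2,4‑dimethylhex‑2‑enoate | CCCCC[C@H]1OC(=O)C[C@@H](O)[C@H](O)/C=C/[C@H](O[Si](C)(C)C(C)(C)C)[C@@H]1OC(=O)/C(C)=C/[C@H](C)CC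
F4 | step 14 | (1S,2S,3R,4R,8R,9S,10R)‑2‑[(tert‑butyldimethylsilyl)oxy]‑8,9‑dihydroxy‑6‑oxo‑4‑pentyl‑5,11‑dioxabicyclo[8.1.0]undecan‑3‑yl (2E,4R)‑2,4‑dimethylhex‑2‑enoate | CCCCC[C@H]1OC(=O)C[C@@H](O)[C@H](O)[C@H]2O[C@@H]2[C@H](O[Si](C)(C)C(C)(C)C)[C@@H]1OC(=O)/C(C)=C/[C@H](C)CC
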